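**Retrosynthetic overview**

1. Rings: A = methoxy-bearing ring, B = 1,4-disubstituted ring, C = phenol ring, D = 1,3-disubstituted ring; target 16 ← its benzyl ether 15 by hydrogenolysis of the ring C O-benzyl group.
2. 15 ← open-chain N-acyloxyphthalimide 14: the 19-membered ring is cut at the bond between ring D and the bridge CH2 bound to it; ring D becomes an aryl bromide and the CH2 a primary radical released by loss of CO2 (nickel-electrocatalytic decarboxylative macrocyclization).
3. Enabling feature: ring A with its CH2CH2 bridge is a 2-arylethyl unit ending in an unbranched CH2, that is, dihydroisoferulic acid (which already holds the 3-oxy-4-methoxy pattern of ring A) minus CO2; the ring D carbon to be bonded lies meta to the ether oxygen between two CH positions, so an unhindered 3-bromophenyl ether serves.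
4. 14 ← acid 13 ← stilbene 11 (Wittig, then diimide) ← aldehyde 4 (ring A–O–ring B by SNAr) + phosphonium salt 9 (ring C–O–ring D by Chan–Lam coupling).
5. Ring order: the four benzene rings are bought; the macrocycle is the only ring formed, in step 10.

Key step: step 10

Remark: the target has no stereocentre, so no stereocontrol is needed; 11 is carried as an E/Z mixture because its double bond is saturated in step 7.

**Route**

Step 1
Reactants: 1 3-(3-hydroxy-4-methoxyphenyl)propanoic acid (dihydroisoferulic acid)
Product: 2 methyl 3-(3-hydroxy-4-methoxyphenyl)propanoate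
Conditions: MeOH, H2SO4 (cat.), reflux
Reagents that add atoms: methanol, CO
Why: Fischer esterification in excess methanol should mask the aliphatic acid while the phenol stays free for step 2.

Step 2
Reactants: 2 methyl 3-(3-hydroxy-4-methoxyphenyl)propanoate; 3 4-fluorobenzaldehyde
Product: 4 methyl 3-[3-(4-formylphenoxy)-4-methoxyphenyl]propanoate
Conditions: K2CO3, DMF, 120 °C
Reagents that add atoms: none
Why: SNAr (addition–elimination) of the phenoxide of 2 at the fluoride-bearing carbon, activated by the para formyl group, should give the ring A–O–ring B diaryl ether, and the methyl ester tolerates anhydrous carbonate.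

Step 3
Reactants: 5 4-(benzyloxy)-3-hydroxybenzaldehyde; 6 (3-bromophenyl)boronic acid
Product: 7 4-(benzyloxy)-3-(3-bromophenoxy)benzaldehyde
Conditions: Cu(OAc)2 (20 mol%), pyridine, 4 Å MS, CH2Cl2, O2 (1 atm), rt
Reagents that add atoms: none
Why: Chan–Lam oxidative C–O coupling should transfer the aryl group from boron to the phenol oxygen at room temperature and leave the C–Br bond, the aldehyde and the benzyl ether untouched.

Step 4
Reactants: 7 4-(benzyloxy)-3-(3-bromophenoxy)benzaldehyde
Product: 8 [4-(benzyloxy)-3-(3-bromophenoxy)phenyl]methanol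
Conditions: NaBH4, MeOH/THF, 0 °C
Reagents that add atoms: none
Why: Borohydride reduction of the aromatic aldehyde should give the benzylic alcohol without touching the aryl bromide or the ethers.

Step 5
Reactants: 8 [4-(benzyloxy)-3-(3-bromophenoxy)phenyl]methanol
Product: 9 {[4-(benzyloxy)-3-(3-bromophenoxy)phenyl]methyl}triphenylphosphonium bromide
Conditions: PPh3·HBr, MeCN, reflux
Reagents that add atoms: triphenylphosphine hydrobromide, [Br-].c1ccc(cc1)[PH+](c1ccccc1)c1ccccc1
Why: Acid-promoted ionization of the para-alkoxy benzylic alcohol and capture by PPh3 (SN1-type phosphonium salt formation) should give the Wittig salt directly, with no halide intermediate.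

Step 6
Reactants: 9 {[4-(benzyloxy)-3-(3-bromophenoxy)phenyl]methyl}triphenylphosphonium bromide; 4 methyl 3-[3-(4-formylphenoxy)-4-methoxyphenyl]propanoate
Product: 11 methyl 3-[3-(4-{2-[4-(benzyloxy)-3-(3-bromophenoxy)phenyl]ethenyl}phenoxy)-4-methoxyphenyl]propanoate (E/Z mixture), via phosphonium ylide 10 (not isolated)
Conditions: KOtBu, THF, 0 °C; then 4, 0 °C to rt
Reagents that add atoms: none
Why: Wittig olefination of the preformed semi-stabilized benzylic ylide with the aromatic aldehyde is fast at 0 °C, so the methyl ester should not be attacked, and the alkene geometry is irrelevant.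

Step 7
Reactants: 11 methyl 3-[3-(4-{2-[4-(benzyloxy)-3-(3-bromophenoxy)phenyl]ethenyl}phenoxy)-4-methoxyphenyl]propanoate
Product: 12 methyl 3-[3-(4-{2-[4-(benzyloxy)-3-(3-bromophenoxy)phenyl]ethyl}phenoxy)-4-methoxyphenyl]propanoate
Conditions: TsNHNH2 (excess, in portions), NaOAc, DME/H2O, reflux
Reagents that add atoms: none
Why: Diimide reduction delivers H2 to the C=C bond in a concerted transfer and, unlike hydrogenation over Pd/C, cannot cleave the C–Br bond or the benzyl ether.

Step 8
Reactants: 12 methyl 3-[3-(4-{2-[4-(benzyloxy)-3-(3-bromophenoxy)phenyl]ethyl}phenoxy)-4-methoxyphenyl]propanoate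
Product: 13 3-[3-(4-{2-[4-(benzyloxy)-3-(3-bromophenoxy)phenyl]ethyl}phenoxy)-4-methoxyphenyl]propanoic acid
Conditions: LiOH, THF/MeOH/H2O, rt; then 1 M HCl
Reagents that add atoms: lithium hydroxide, [Li+].[OH-]
Why: Saponification of the unhindered methyl ester should proceed at room temperature without affecting the aryl ethers or the aryl bromide.

Step 9
Reactants: 13 3-[3-(4-{2-[4-(benzyloxy)-3-(3-bromophenoxy)phenyl]ethyl}phenoxy)-4-methoxyphenyl]propanoic acid
Product: 14 1,3-dioxoisoindolin-2-yl 3-[3-(4-{2-[4-(benzyloxy)-3-(3-bromophenoxy)phenyl]ethyl}phenoxy)-4-methoxyphenyl]propanoate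
Conditions: N-hydroxyphthalimide, DIC, DMAP (cat.), CH2Cl2, rt
Reagents that add atoms: N-hydroxyphthalimide, ON1C(=O)c2ccccc2C1=O
Why: Steglich-type carbodiimide esterification should give the bench-stable redox-active ester whose easy one-electron reduction the key step requires.

Step 10
Reactants: 14 1,3-dioxoisoindolin-2-yl 3-[3-(4-{2-[4-(benzyloxy)-3-(3-bromophenoxy)phenyl]ethyl}phenoxy)-4-methoxyphenyl]propanoate
Product: 15 O-benzyl ether of the target (19-membered macrocycle with OCH2Ph on ring C)
Conditions: NiCl2·6H2O (30 mol%), 2,2'-bipyridine (30 mol%), LiCl, NMP, Mg anode, RVC cathode plated with Ag nanoparticles (from AgNO3), constant current, rt; 14 added by syringe pump (final ca. 2 mM)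
Reagents that add atoms: none
Why: Proposed new method: zerovalent nickel on bipyridine, regenerated at the cathode, should insert into the only C–Br bond of 14 (ring D), while one-electron reduction of the N-acyloxyphthalimide (at the silver-coated cathode or by monovalent nickel) expels phthalimide anion and CO2 and leaves a primary radical on the bridge carbon β to ring A; capture of this radical by the divalent arylnickel bromide of the same molecule gives a trivalent aryl(alkyl)nickel centre, and reductive elimination forms the ring D C(sp2)–CH2 bond. The closest known reaction type is the intermolecular nickel-electrocatalytic decarboxylative arylation of primary redox-active esters with aryl bromides (a reductive aryl–alkyl cross-electrophile coupling); new is its use to close a macrocycle. The one ring closed is the 19-membered macrocycle, closed end to end with the new bond endocyclic and made by reductive elimination at nickel; no stereocentre is formed and the target has none. The step needs ring closure to outrun oligomerization, hydrogen-atom capture by the radical and hydrodebromination: syringe-pump addition keeps free 14 near millimolar, the arylnickel partner is persistent and tethered to the radical, the 2-arylethyl radical has no productive rearrangement (its 1,2-aryl shift is degenerate), and the two diaryl ether hinges together with the 1,3-substitution of rings A, C and D fold the chain so that its ends can meet. Chemoselectivity rests on 14 holding exactly one C–Br bond and one redox-active ester, while the benzyl, methyl and diaryl ether C–O bonds are inert to bipyridine-ligated nickel at room temperature.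

Step 11
Reactants: 15 O-benzyl ether of the target
Product: 16 CNP0132125.0 (target)
Conditions: H2 (1 atm), Pd/C, EtOAc/MeOH, rt
Reagents that add atoms: none
Why: Hydrogenolysis of the benzyl aryl ether over Pd/C should free the ring C phenol, while the methyl ether, the two diaryl ethers and the saturated bridges are inert.

**Compound list**

1 | 3-(3-hydroxy-4-methoxyphenyl)propanoic acid (dihydroisoferulic acid) | OC(=O)CCc1ccc(OC)c(O)c1 | starting material
2 | methyl 3-(3-hydroxy-4-methoxyphenyl)propanoate | COC(=O)CCc1ccc(OC)c(O)c1 | intermediate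
3 | 4-fluorobenzaldehyde | O=Cc1ccc(F)cc1 | starting material
4 | methyl 3-[3-(4-formylphenoxy)-4-methoxyphenyl]propanoate | COC(=O)CCc1ccc(OC)c(Oc2ccc(C=O)cc2)c1 | intermediate
5 | 4-(benzyloxy)-3-hydroxybenzaldehyde | O=Cc1ccc(OCc2ccccc2)c(O)c1 | starting material
6 | (3-bromophenyl)boronic acid | OB(O)c1cccc(Br)c1 | starting material
7 | 4-(benzyloxy)-3-(3-bromophenoxy)benzaldehyde | O=Cc1ccc(OCc2ccccc2)c(Oc2cccc(Br)c2)c1 | intermediate
8 | [4-(benzyloxy)-3-(3-bromophenoxy)phenyl]methanol | OCc1ccc(OCc2ccccc2)c(Oc2cccc(Br)c2)c1 | intermediate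
9 | {[4-(benzyloxy)-3-(3-bromophenoxy)phenyl]methyl}triphenylphosphonium bromide | [Br-].Brc1cccc(Oc2cc(C[P+](c3ccccc3)(c3ccccc3)c3ccccc3)ccc2OCc2ccccc2)c1 | intermediate
10 | phosphonium ylide of 9, {[4-(benzyloxy)-3-(3-bromophenoxy)phenyl]methylidene}triphenylphosphorane (not isolated) | Brc1cccc(Oc2cc(C=P(c3ccccc3)(c3ccccc3)c3ccccc3)ccc2OCc2ccccc2)c1 | intermediate
11 | methyl 3-[3-(4-{2-[4-(benzyloxy)-3-(3-bromophenoxy)phenyl]ethenyl}phenoxy)-4-methoxyphenyl]propanoate (E/Z mixture, double bond geometry undefined) | COC(=O)CCc1ccc(OC)c(Oc2ccc(C=Cc3ccc(OCc4ccccc4)c(Oc4cccc(Br)c4)c3)cc2)c1 | intermediate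
12 | methyl 3-[3-(4-{2-[4-(benzyloxy)-3-(3-bromophenoxy)phenyl]ethyl}phenoxy)-4-methoxyphenyl]propanoate | COC(=O)CCc1ccc(OC)c(Oc2ccc(CCc3ccc(OCc4ccccc4)c(Oc4cccc(Br)c4)c3)cc2)c1 | intermediate
13 | 3-[3-(4-{2-[4-(benzyloxy)-3-(3-bromophenoxy)phenyl]ethyl}phenoxy)-4-methoxyphenyl]propanoic acid | OC(=O)CCc1ccc(OC)c(Oc2ccc(CCc3ccc(OCc4ccccc4)c(Oc4cccc(Br)c4)c3)cc2)c1 | intermediate
14 | 1,3-dioxoisoindolin-2-yl 3-[3-(4-{2-[4-(benzyloxy)-3-(3-bromophenoxy)phenyl]ethyl}phenoxy)-4-methoxyphenyl]propanoate | O=C(CCc1ccc(OC)c(Oc2ccc(CCc3ccc(OCc4ccccc4)c(Oc4cccc(Br)c4)c3)cc2)c1)ON1C(=O)c2ccccc2C1=O | intermediate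
15 | O-benzyl ether of the target: 19-membered macrocycle, ring A (OMe) –O– ring B (1,4) –CH2CH2– ring C (OBn) –O– ring D (1,3) –CH2CH2– ring A | COc1ccc2cc1Oc1ccc(cc1)CCc1ccc(OCc3ccccc3)c(c1)Oc1cccc(c1)CC2 | intermediate
16 | CNP0132125.0, the macrocyclic bis(bibenzyl) with free phenol on ring C (no stereocentre) | COc1ccc2cc1Oc1ccc(cc1)CCc1ccc(O)c(c1)Oc1cccc(c1)CC2 | target

**Step count and risk**

Total steps: 11. Longest linear sequence: 9 steps (steps 3 to 11, from 5 and 6 to 16).

Steps most likely to fail:

Step 10 (Proposed new method). Ring closure may be outrun by intermolecular coupling, by hydrogen-atom capture of the radical or by hydrodebromination, so that oligomers and reduced open-chain material form in place of the macrocycle. The fallback uses known chemistry and sets out from 14. Irradiation with bis(catecholato)diboron in DMAc under blue LEDs (metal-free photoinduced decarboxylative borylation, which tolerates aryl bromides) should give the catechol boronate 2-{2-[3-(4-{2-[4-(benzyloxy)-3-(3-bromophenoxy)phenyl]ethyl}phenoxy)-4-methoxyphenyl]ethyl}-1,3,2-benzodioxaborole F1 (not isolated). Pinacol and Et3N in the same flask should convert it into the pinacol boronate 2-{2-[3-(4-{2-[4-(benzyloxy)-3-(3-bromophenoxy)phenyl]ethyl}phenoxy)-4-methoxyphenyl]ethyl}-4,4,5,5-tetramethyl-1,3,2-dioxaborolane F2. Intramolecular B-alkyl Suzuki–Miyaura coupling of F2 under pseudo-high dilution (Pd(OAc)2, RuPhos, K3PO4, toluene/H2O, 90 °C, syringe-pump addition) should then form the same ring D–CH2 bond without free radicals and come back to the route at 15.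

Step 3. Slow aryl transfer to the hindered ortho-benzyloxy phenol may let protodeboronation and oxidative homocoupling consume the boronic acid before the ether forms. The fallback sets out from 5: Ullmann-type C–O coupling with 1-bromo-3-iodobenzene (CuI, picolinic acid, K3PO4, DMSO, 80 °C), in which copper should react selectively at the C–I bond, comes back to the route at 7. Compound outside the list made on the way: none F0.

Step 7. Diimide may disproportionate faster than it transfers hydrogen to the conjugated 1,2-diaryl double bond, so that conversion stalls, and forcing the reduction with heterogeneous hydrogenation would risk loss of bromide and of the benzyl group. The fallback builds the bridge at the saturated level with no alkene and sets out from 8. SOCl2 (CH2Cl2, 0 °C) should give 1-(benzyloxy)-2-(3-bromophenoxy)-4-(chloromethyl)benzene F3. Zinc dust and LiCl in THF at rt should insert only into the benzylic C–Cl bond to give {[4-(benzyloxy)-3-(3-bromophenoxy)phenyl]methyl}zinc chloride F4 (not isolated). Its addition to aldehyde 4 (ester tolerated) should give racemic methyl 3-[3-(4-{2-[4-(benzyloxy)-3-(3-bromophenoxy)phenyl]-1-hydroxyethyl}phenoxy)-4-methoxyphenyl]propanoate F5. Ionic deoxygenation (Et3SiH, TFA, CH2Cl2, 0 °C), through the benzylic cation stabilized by the para-aryloxy group of ring B, should remove the hydroxyl and its stereocentre and come back to the route at 12.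

Further compounds

F1 | step 10 | 2-{2-[3-(4-{2-[4-(benzyloxy)-3-(3-bromophenoxy)phenyl]ethyl}phenoxy)-4-methoxyphenyl]ethyl}-1,3,2-benzodioxaborole | COc1ccc(CCB2Oc3ccccc3O2)cc1Oc1ccc(CCc2ccc(OCc3ccccc3)c(Oc3cccc(Br)c3)c2)cc1
F2 | step 10 | 2-{2-[3-(4-{2-[4-(benzyloxy)-3-(3-bromophenoxy)phenyl]ethyl}phenoxy)-4-methoxyphenyl]ethyl}-4,4,5,5-tetramethyl-1,3,2-dioxaborolane | COc1ccc(CCB2OC(C)(C)C(C)(C)O2)cc1Oc1ccc(CCc2ccc(OCc3ccccc3)c(Oc3cccc(Br)c3)c2)cc1
F0 | step 3 | none | none
F3 | step 7 | 1-(benzyloxy)-2-(3-bromophenoxy)-4-(chloromethyl)benzene | ClCc1ccc(OCc2ccccc2)c(Oc2cccc(Br)c2)c1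
F4 | step 7 | {[4-(benzyloxy)-3-(3-bromophenoxy)phenyl]methyl}zinc chloride | Cl[Zn]Cc1ccc(OCc2ccccc2)c(Oc2cccc(Br)c2)c1
F5 | step 7 | methyl 3-[3-(4-{2-[4-(benzyloxy)-3-(3-bromophenoxy)phenyl]-1-hydroxyethyl}phenoxy)-4-methoxyphenyl]propanoate (racemic) | COC(=O)CCc1ccc(OC)c(Oc2ccc(C(O)Cc3ccc(OCc4ccccc4)c(Oc4cccc(Br)c4)c3)cc2)c1
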